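## Retrosynthetic overview

1. The C1 stereocentre is set last by face-selective hydrogenation of a ring A C1=C2 alkene; the cis-bromohydrin (C3, C4) comes from an α'-bromo enone by asymmetric transfer hydrogenation with dynamic kinetic resolution.
2. The C3 oxygen is introduced by allylic C–H oxidation of the ring A alkene (a C–O bond) once ring B is finished.
3. The ring B trans-bromochloride comes from a C1–O–C9 bridged bromo ether, opened by chloride with retention through a bromonium ion (new step); the same step unveils the C1=C2 alkene.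
4. Key bond: the C9–O bond, made by intramolecular bromoetherification of the C1 tertiary alcohol onto the ring B alkene; this tether relays the spiro centre to C9 and C10.
5. Ring order: ring A comes from 3-methylcyclohexenone; ring B and the spiro centre are formed second by a catalytic asymmetric Diels–Alder reaction of the exocyclic enone with isoprene.

Locants used throughout (spiro[5.5]undecane): C1 = CHMe, C3 = CHOH, C4 = CHBr, C5 = CMe2, C6 = spiro, C9 = C(Me)Cl, C10 = CHBr; ring A = C1–C6, ring B = C6–C11.

Assumption: the IDPi enantiomer used is the one that gives (6R)-7, and the (S,S) ruthenium catalyst is taken to give the 3R carbinol (alkenyl in the role of aryl); if either sense is opposite, the antipodal catalyst is used.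

## Route

Step 1
Reactants: 1 3-methylcyclohex-2-en-1-one
Product: 5 3,3-dimethyl-2-methylidenecyclohexan-1-one, via magnesium enolate 2 (not isolated), via Mannich base 3 (not isolated), via ammonium iodide 4 (not isolated)
Conditions: MeMgBr, CuBr·SMe2 (5 mol%), THF, −30 °C; then CH2=NMe2+ I−, −30 to 23 °C; then MeI, Et2O, 23 °C; then aq. NaHCO3, CH2Cl2, 23 °C
Reagents that add atoms: methylmagnesium bromide C[Mg]Br; dimethylmethylideneammonium iodide C=[N+](C)C.[I-]
Why: Copper-catalysed conjugate addition gives the enolate regiospecifically at C2, a Mannich reaction with the iminium salt installs the aminomethyl group there, and N-methylation followed by Hofmann-type β-elimination unveils the exocyclic enone; no stereocentre is formed.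

Step 2
Reactants: 5 3,3-dimethyl-2-methylidenecyclohexan-1-one; 6 isoprene (2-methylbuta-1,3-diene)
Product: 7 (6R)-5,5,9-trimethylspiro[5.5]undec-8-en-1-one
Conditions: isoprene (5 equiv), chiral imidodiphosphorimidate (IDPi) Brønsted acid (2 mol%), CHCl3, −40 °C
Reagents that add atoms: none
Why: Brønsted acid-catalysed asymmetric Diels–Alder reaction of an exocyclic enone, a known spirocyclisation type: the confined chiral counter-anion shields one face of the protonated enone, isoprene adds with "para" regiochemistry, and the spiro centre C6 is set as R.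

Step 3
Reactants: 7 (6R)-5,5,9-trimethylspiro[5.5]undec-8-en-1-one
Product: 8 (6R)-1,5,5,9-tetramethylspiro[5.5]undec-8-en-1-ol as both C1 epimers
Conditions: MeLi (2 equiv), Et2O, −78 to 0 °C; then H2O
Reagents that add atoms: methyllithium C[Li]
Why: 1,2-addition of an organolithium to the hindered ketone; the new C1 carbinol centre forms without useful control, which does not matter because C1 becomes sp2 again in step 5.

Step 4
Reactants: 8 (6R)-1,5,5,9-tetramethylspiro[5.5]undec-8-en-1-ol
Product: 9 (6R,9S,10S)-10-bromo-1,9-epoxy-1,5,5,9-tetramethylspiro[5.5]undecane as both C1 epimers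
Conditions: NBS (1.1 equiv), CH2Cl2, 0 °C, dark
Reagents that add atoms: N-bromosuccinimide O=C1CCC(=O)N1Br
Why: Intramolecular bromoetherification (Markovnikov six-membered closure, as in the terpineol-to-bromocineole cyclisation): the C1 oxygen can reach C9 only on the ring B face that carries C1, and bromine must add anti, so the spiro centre fixes C9 (S, oxygen syn to C1) and C10 (S, bromine on the C5 face) whatever the C1 configuration.

Step 5
Reactants: 9 (6R,9S,10S)-10-bromo-1,9-epoxy-1,5,5,9-tetramethylspiro[5.5]undecane
Product: 11 (6R,9S,10S)-10-bromo-9-chloro-1,5,5,9-tetramethylspiro[5.5]undec-1-ene, via dichloroborinate 10 (not isolated)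
Conditions: BCl3 (2.2 equiv), 2,6-di-tert-butyl-4-methylpyridine (1.2 equiv), CH2Cl2, −78 to 0 °C; then H2O
Reagents that add atoms: boron trichloride ClB(Cl)Cl
Why: Proposed new method: BCl3-triggered double C–O scission of a bridged β-bromo di-tertiary ether with retentive chloride delivery — BCl3 binds the ether oxygen, the strained C1–O bond (not deactivated by bromine) ionises first and the C1 cation loses the C2 proton to the pyridine base (E1, Zaitsev) to give borinate 10; on warming the C9–O–BCl2 bond ionises, the trans C10 bromine closes to a bromonium ion on the C5 face, and chloride opens it at the tertiary carbon from the face the oxygen has just left, so the C9–Cl bond forms with net retention (9S) and the trans-bromochloride results; the closest known reactions are BCl3 cleavage of tertiary ethers to chlorides, hydrogen halide opening of cineole, and bromonium-mediated retentive substitution of β-bromo alcohols.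

Step 6
Reactants: 11 (6R,9S,10S)-10-bromo-9-chloro-1,5,5,9-tetramethylspiro[5.5]undec-1-ene
Product: 13 (6R,9S,10S)-10-bromo-9-chloro-1,5,5,9-tetramethylspiro[5.5]undec-1-en-3-one, via allylic peroxide 12 (not isolated)
Conditions: Rh2(cap)4 (cap = caprolactamate, 1 mol%), t-BuOOH (5 equiv), K2CO3 (0.5 equiv), CH2Cl2, 23 °C
Reagents that add atoms: tert-butyl hydroperoxide CC(C)(C)OO
Why: Catalytic allylic C–H oxidation (tert-butylperoxyl radical chain, then Kornblum–DeLaMare-type collapse of the allylic peroxide): C3 is the only ring allylic methylene, so the C3–O bond and the conjugated enone form regioselectively and no stereocentre is touched.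

Step 7
Reactants: 13 (6R,9S,10S)-10-bromo-9-chloro-1,5,5,9-tetramethylspiro[5.5]undec-1-en-3-one
Product: 16 (6S,9S,10S)-4,10-dibromo-9-chloro-1,5,5,9-tetramethylspiro[5.5]undec-1-en-3-one as both C4 epimers, via lithium dienolate 14 (not isolated), via silyl dienol ether 15 (not isolated)
Conditions: LiN(SiMe3)2 (1.2 equiv), Me3SiCl (1.3 equiv), THF, −78 °C; then NBS (1.05 equiv), −78 °C; then H2O
Reagents that add atoms: N-bromosuccinimide O=C1CCC(=O)N1Br
Why: Kinetic α'-deprotonation of the cross-conjugated enone (C4 is the only α' position, as in isophorone), silylation and electrophilic bromination of the silyl dienol ether give the C4 bromide; ring B looks almost symmetric from ring A, so no diastereocontrol is expected, and none is needed because C4 stays epimerisable and is corrected in step 8.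

Step 8
Reactants: 16 (6S,9S,10S)-4,10-dibromo-9-chloro-1,5,5,9-tetramethylspiro[5.5]undec-1-en-3-one
Product: 17 (3R,4S,6S,9S,10S)-4,10-dibromo-9-chloro-1,5,5,9-tetramethylspiro[5.5]undec-1-en-3-ol
Conditions: RuCl(p-cymene)[(S,S)-TsDPEN] (2 mol%), HCO2H/Et3N (5:2), CH2Cl2, 25 °C
Reagents that add atoms: none
Why: Noyori–Ikariya asymmetric transfer hydrogenation with dynamic kinetic resolution (known for cyclic α-halo ketones, which give cis-halohydrins): Et3N epimerises C4 through the dienol, the catalyst fixes C3 as R by reagent control, and only the C4 epimer whose C–Br bond lies anti to the incoming hydride is reduced fast, giving the cis (3R,4S) bromohydrin.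

Step 9
Reactants: 17 (3R,4S,6S,9S,10S)-4,10-dibromo-9-chloro-1,5,5,9-tetramethylspiro[5.5]undec-1-en-3-ol
Product: 18 (1S,3R,4S,6S,9S,10S)-4,10-dibromo-9-chloro-1,5,5,9-tetramethylspiro[5.5]undecan-3-ol
Conditions: H2 (1 atm), PtO2 (5 mol%), EtOAc, 23 °C
Reagents that add atoms: none
Why: Heterogeneous catalytic hydrogenation: hydrogen is expected to add to the C1=C2 alkene from the face opposite the C3 hydroxyl, the C4 bromine and the C11 methylene, which places the C1 methyl cis to OH and Br (1S); PtO2 is chosen because it leaves unactivated alkyl bromides and chlorides intact.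

## Compound list

1 | 3-methylcyclohex-2-en-1-one | CC1=CC(=O)CCC1 | starting material
2 | bromomagnesium 3,3-dimethylcyclohex-1-en-1-olate | CC1(C)CCCC(O[Mg]Br)=C1 | intermediate
3 | 2-[(dimethylamino)methyl]-3,3-dimethylcyclohexan-1-one (racemic) | CN(C)CC1C(=O)CCCC1(C)C | intermediate
4 | [(2,2-dimethyl-6-oxocyclohexyl)methyl]trimethylammonium iodide (racemic) | C[N+](C)(C)CC1C(=O)CCCC1(C)C.[I-] | intermediate
5 | 3,3-dimethyl-2-methylidenecyclohexan-1-one | C=C1C(=O)CCCC1(C)C | intermediate
6 | isoprene (2-methylbuta-1,3-diene) | C=CC(C)=C | starting material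
7 | (6R)-5,5,9-trimethylspiro[5.5]undec-8-en-1-one | O=C1CCCC(C)(C)[C@]12CCC(C)=CC2 | intermediate
8 | (6R)-1,5,5,9-tetramethylspiro[5.5]undec-8-en-1-ol (both C1 epimers, C1 left undefined) | CC1(O)CCCC(C)(C)[C@]12CCC(C)=CC2 | intermediate
9 | (6R,9S,10S)-10-bromo-1,9-epoxy-1,5,5,9-tetramethylspiro[5.5]undecane (oxygen bridges C1 and C9; both C1 epimers, C1 left undefined) | CC1(O2)CCCC(C)(C)[C@]13CC[C@@]2(C)[C@@H](Br)C3 | intermediate
10 | (6R,9S,10S)-10-bromo-9-(dichloroboranyloxy)-1,5,5,9-tetramethylspiro[5.5]undec-1-ene | CC1=CCCC(C)(C)[C@]12CC[C@](C)(OB(Cl)Cl)[C@@H](Br)C2 | intermediate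
11 | (6R,9S,10S)-10-bromo-9-chloro-1,5,5,9-tetramethylspiro[5.5]undec-1-ene | CC1=CCCC(C)(C)[C@]12CC[C@](C)(Cl)[C@@H](Br)C2 | intermediate
12 | (6R,9S,10S)-10-bromo-3-(tert-butylperoxy)-9-chloro-1,5,5,9-tetramethylspiro[5.5]undec-1-ene (both C3 epimers, C3 left undefined) | CC1=CC(OOC(C)(C)C)CC(C)(C)[C@]12CC[C@](C)(Cl)[C@@H](Br)C2 | intermediate
13 | (6R,9S,10S)-10-bromo-9-chloro-1,5,5,9-tetramethylspiro[5.5]undec-1-en-3-one | CC1=CC(=O)CC(C)(C)[C@]12CC[C@](C)(Cl)[C@@H](Br)C2 | intermediate
14 | lithium (6S,9S,10S)-10-bromo-9-chloro-1,5,5,9-tetramethylspiro[5.5]undeca-1,3-dien-3-olate | CC1=CC(O[Li])=CC(C)(C)[C@]12CC[C@](C)(Cl)[C@@H](Br)C2 | intermediate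
15 | (6S,9S,10S)-10-bromo-9-chloro-1,5,5,9-tetramethyl-3-(trimethylsilyloxy)spiro[5.5]undeca-1,3-diene | CC1=CC(O[Si](C)(C)C)=CC(C)(C)[C@]12CC[C@](C)(Cl)[C@@H](Br)C2 | intermediate
16 | (6S,9S,10S)-4,10-dibromo-9-chloro-1,5,5,9-tetramethylspiro[5.5]undec-1-en-3-one (both C4 epimers, C4 left undefined) | CC1=CC(=O)C(Br)C(C)(C)[C@]12CC[C@](C)(Cl)[C@@H](Br)C2 | intermediate
17 | (3R,4S,6S,9S,10S)-4,10-dibromo-9-chloro-1,5,5,9-tetramethylspiro[5.5]undec-1-en-3-ol | CC1=C[C@@H](O)[C@@H](Br)C(C)(C)[C@]12CC[C@](C)(Cl)[C@@H](Br)C2 | intermediate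
18 | (1S,3R,4S,6S,9S,10S)-4,10-dibromo-9-chloro-1,5,5,9-tetramethylspiro[5.5]undecan-3-ol | C[C@H]1C[C@@H](O)[C@@H](Br)C(C)(C)[C@]12CC[C@](C)(Cl)[C@@H](Br)C2 | target

## Step count and risks

Total steps: 9. Longest linear sequence: 9 steps (from 1).

Step 5 (the proposed new step). The C1 cation next to the spiro centre may undergo a 1,2-alkyl shift or give some exocyclic alkene, and chloride could attack before the bromine bridges, which would erode the C9 configuration. The fallback uses known chemistry and sets out from 9. Me3SiOTf and 2,6-lutidine in CH2Cl2 at −78 °C effect an eliminative ether cleavage (the reaction used to remove tert-butyl ethers), giving (6R,9S,10S)-10-bromo-1,5,5,9-tetramethyl-9-(trimethylsilyloxy)spiro[5.5]undec-1-ene F1. Concentrated HCl in CH2Cl2 at 0 °C then replaces the tertiary oxygen by chloride with retention through the bromonium ion (the classical behaviour of β-bromo alcohols). The fallback comes back to the route at 11.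

Step 8. Epimerisation at the neopentyl C4 may be too slow for a dynamic resolution, the catalyst may reduce the C=C bond, or the tertiary chloride may solvolyse in the formic acid medium. The fallback sets out from 16. Reduction with i-Bu2AlH in CH2Cl2 at −78 °C is substrate-controlled and gives a cis-bromohydrin from each C4 epimer: 17 and its ring A diastereomer (3S,4R,6S,9S,10S)-4,10-dibromo-9-chloro-1,5,5,9-tetramethylspiro[5.5]undec-1-en-3-ol F2. These are separated by chromatography; F2 is oxidised back to 16 with MnO2, re-equilibrated at C4 with Et3N and recycled. The fallback comes back to the route at 17.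

Step 9. Facial selectivity rests on sterics only; a hydroxyl-directed (syn) addition would give the C1 epimer, and hydrogenolysis of the allylic C–O bond is possible. The fallback sets out from 17. Redox isomerisation of the allylic alcohol with [Ir(cod)(PCy3)(py)]PF6 (activated with H2, then run under N2 in THF) moves the C3 hydrogen suprafacially to C1, on the face opposite the former hydroxyl. This gives (1S,4S,6S,9S,10S)-4,10-dibromo-9-chloro-1,5,5,9-tetramethylspiro[5.5]undecan-3-one F3 with the C1 methyl cis to bromine. NaBH4 in MeOH at −20 °C then adds hydride anti to the axial C4 bromine and restores the cis-bromohydrin. The fallback comes back to the route at 18.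

Further compounds
F1 | step 5 | (6R,9S,10S)-10-bromo-1,5,5,9-tetramethyl-9-(trimethylsilyloxy)spiro[5.5]undec-1-ene | CC1=CCCC(C)(C)[C@]12CC[C@](C)(O[Si](C)(C)C)[C@@H](Br)C2
F2 | step 8 | (3S,4R,6S,9S,10S)-4,10-dibromo-9-chloro-1,5,5,9-tetramethylspiro[5.5]undec-1-en-3-ol | CC1=C[C@H](O)[C@H](Br)C(C)(C)[C@]12CC[C@](C)(Cl)[C@@H](Br)C2
F3 | step 9 | (1S,4S,6S,9S,10S)-4,10-dibromo-9-chloro-1,5,5,9-tetramethylspiro[5.5]undecan-3-one | C[C@H]1CC(=O)[C@@H](Br)C(C)(C)[C@]12CC[C@](C)(Cl)[C@@H](Br)C2
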